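**Plan**

- Retrosynthetic cuts: the three O-benzyl groups; lactone C3–CH2Ar (enolate alkylation); lactone C3–C4, which opens the γ-lactone to the diazoacetate of a 3-arylpropanol; then benzofuran O1–C2 and C2–C3 (cationic closure, aldol) and the aryl–CH2CO homologation.
- Forward order: the dihydrobenzofuran ring is built first on 5-allyl-2-hydroxy-3-methoxybenzaldehyde, the allyl group becomes the ArCH2CH2CH2OH chain, the γ-lactone ring is closed on that chain by intramolecular carbene C–H insertion, and the second benzyl group is added last.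
- Enabling feature: lactone C4 is, in the open chain, the unactivated central CH2 of ArCH2–CH2–CH2–O, placed 1,5 to the carbene carbon across the ester O. Insertion into its C–H bond forms C3–C4 and the five-membered ring at once; O–CH2 (four-ring) and ArCH2 (six-ring) are the only rivals.
- Stereochemistry: benzofuran C3 from the (S)-oxazolidinone aldol; C2 from thermodynamic trans closure next to C3; lactone C4 from the chiral catalyst Rh2(4R-MPPIM)4; lactone C3 from alkylation anti to the C4 substituent.

Key step: step 11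

Assumption: Rh2(4R-MPPIM)4 (MPPIM = methyl 2-oxo-1-(3-phenylpropanoyl)imidazolidine-4-carboxylate) is taken as the catalyst enantiomer that gives the 4R lactone, as with simple 3-arylpropyl diazoacetates; compounds 1, 5, 8 and 20 are taken as commercial.

Abbreviation used in names: DHB-5-yl = (2S,3R)-2-[4-(benzyloxy)-3-methoxyphenyl]-3-[(benzyloxy)methyl]-7-methoxy-2,3-dihydro-1-benzofuran-5-yl.

**Route**

Step 1
Reactants: 1 5-allyl-2-hydroxy-3-methoxybenzaldehyde
Product: 2 5-allyl-3-methoxy-2-(methoxymethoxy)benzaldehyde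
Conditions: MOMCl, iPr2NEt, CH2Cl2, 0 °C to rt
Reagents that add atoms: chloromethyl methyl ether (MOMCl), COCCl
Why: Williamson-type O-alkylation masks the phenol as an acetal that should tolerate the basic, hydride and boron steps ahead and is lost later under the acid that closes the furan ring.

Step 2
Reactants: 2 5-allyl-3-methoxy-2-(methoxymethoxy)benzaldehyde
Product: 3 1-[5-allyl-3-methoxy-2-(methoxymethoxy)phenyl]-2,2,2-trichloroethan-1-ol (racemic)
Conditions: CHCl3, DBU, 0 °C to rt
Reagents that add atoms: chloroform, ClC(Cl)Cl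
Why: Base-mediated addition of the trichloromethyl anion to an aromatic aldehyde (trichloromethyl carbinol formation) is general; the new carbinol centre is racemic and is erased in step 3.

Step 3
Reactants: 3 1-[5-allyl-3-methoxy-2-(methoxymethoxy)phenyl]-2,2,2-trichloroethan-1-ol
Product: 4 [5-allyl-3-methoxy-2-(methoxymethoxy)phenyl]acetic acid
Conditions: NaBH4, NaOH, t-BuOH, 55 °C; then aq. KHSO4 to pH 4, 0 °C
Reagents that add atoms: sodium hydroxide, [Na+].[OH-]
Why: Jocic–Reeve-type reductive homologation, in which base-induced loss of chloride and hydride delivery to the benzylic carbon should turn the CH(OH)CCl3 unit into CH2CO2H under basic conditions that spare the acetal and the allyl group.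

Step 4
Reactants: 4 [5-allyl-3-methoxy-2-(methoxymethoxy)phenyl]acetic acid; 5 (S)-4-benzyl-1,3-oxazolidin-2-one
Product: 7 (4S)-3-{[5-allyl-3-methoxy-2-(methoxymethoxy)phenyl]acetyl}-4-benzyl-1,3-oxazolidin-2-one, via mixed pivalic anhydride 6 (not isolated)
Conditions: PivCl, Et3N, THF, −20 °C; then 5, LiCl, −20 °C to rt
Reagents that add atoms: none
Why: N-acylation of the oxazolidinone through the mixed anhydride (LiCl/Et3N protocol) is the standard mild entry to Evans imides and needs no strong base.

Step 5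
Reactants: 7 (4S)-3-{[5-allyl-3-methoxy-2-(methoxymethoxy)phenyl]acetyl}-4-benzyl-1,3-oxazolidin-2-one; 8 4-(benzyloxy)-3-methoxybenzaldehyde
Product: 10 (4S)-3-[(2S,3S)-2-[5-allyl-3-methoxy-2-(methoxymethoxy)phenyl]-3-[4-(benzyloxy)-3-methoxyphenyl]-3-hydroxypropanoyl]-4-benzyl-1,3-oxazolidin-2-one, via dibutylboron Z-enolate 9 (not isolated)
Conditions: Bu2BOTf, iPr2NEt, CH2Cl2, 0 °C; then 8, −78 to 0 °C; pH 7 buffer, MeOH, H2O2, 0 °C
Reagents that add atoms: none
Why: Evans syn-aldol reaction, in which the Z-boron enolate reacts through a closed Zimmerman–Traxler transition state on the face away from the auxiliary benzyl group, fixing the aryl-bearing carbon as S (the future benzofuran C3); the syn carbinol centre formed with it is re-set in step 7.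

Step 6
Reactants: 10 the aldol adduct of step 5
Product: 11 (1S,2R)-2-[5-allyl-3-methoxy-2-(methoxymethoxy)phenyl]-1-[4-(benzyloxy)-3-methoxyphenyl]propane-1,3-diol
Conditions: LiBH4, MeOH (1 equiv), THF, 0 °C to rt
Reagents that add atoms: none
Why: Reductive cleavage of the N-acyloxazolidinone with LiBH4 should give the primary alcohol without touching the adjacent stereocentre, the acetal, the ethers or the alkene, and returns the auxiliary.

Step 7
Reactants: 11 (1S,2R)-2-[5-allyl-3-methoxy-2-(methoxymethoxy)phenyl]-1-[4-(benzyloxy)-3-methoxyphenyl]propane-1,3-diol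
Product: 13 [(2S,3R)-5-allyl-2-[4-(benzyloxy)-3-methoxyphenyl]-7-methoxy-2,3-dihydro-1-benzofuran-3-yl]methanol, via free phenol triol 12 (not isolated)
Conditions: HCl (conc., cat.), MeOH/THF, 40 °C
Reagents that add atoms: none
Why: Acid-catalysed phenylcoumaran ring closure, in which acid removes the acetal and ionises the benzylic alcohol para to the benzyloxy group, the freed phenol captures the cation in a 5-exo closure, and reversible ionisation should deliver the favoured 2,3-trans ring (C2 S) under control of the fixed C3 centre.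

Step 8
Reactants: 13 [(2S,3R)-5-allyl-2-[4-(benzyloxy)-3-methoxyphenyl]-7-methoxy-2,3-dihydro-1-benzofuran-3-yl]methanol
Product: 14 (2S,3R)-5-allyl-2-[4-(benzyloxy)-3-methoxyphenyl]-3-[(benzyloxy)methyl]-7-methoxy-2,3-dihydro-1-benzofuran
Conditions: NaH, BnBr, Bu4NI (cat.), DMF, 0 °C to rt
Reagents that add atoms: benzyl bromide, BrCc1ccccc1
Why: Williamson benzylation masks the only free hydroxyl, so that the later carbene meets no O–H bond, with a group that leaves together with the other benzyl ethers at the end.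

Step 9
Reactants: 14 (2S,3R)-5-allyl-2-[4-(benzyloxy)-3-methoxyphenyl]-3-[(benzyloxy)methyl]-7-methoxy-2,3-dihydro-1-benzofuran
Product: 16 3-(DHB-5-yl)propan-1-ol, via B-alkyl-9-BBN adduct 15 (not isolated)
Conditions: 9-BBN, THF, 0 °C to rt; then NaOH (aq), H2O2, 0 °C to rt
Reagents that add atoms: hydrogen peroxide, OO
Why: Hydroboration–oxidation with 9-BBN places boron on the terminal alkene carbon for steric reasons, so oxidation should give the anti-Markovnikov primary alcohol of the 3-arylpropyl chain.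

Step 10
Reactants: 16 3-(DHB-5-yl)propan-1-ol
Product: 18 3-(DHB-5-yl)propyl diazoacetate, via glyoxylate tosylhydrazone ester 17 (not isolated)
Conditions: TsNHN=CHCOCl, PhNMe2, CH2Cl2, 0 °C; then Et3N, 0 °C to rt
Reagents that add atoms: glyoxylic acid chloride p-toluenesulfonylhydrazone, Cc1ccc(cc1)S(=O)(=O)NN=CC(Cl)=O
Why: Diazoacetylation by acylation with the acid chloride hydrazone followed by amine-induced loss of p-toluenesulfinate (Bamford–Stevens-type elimination) is a mild, general route from primary alcohols to diazoacetates.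

Step 11
Reactants: 18 3-(DHB-5-yl)propyl diazoacetate
Product: 19 (4R)-4-[(DHB-5-yl)methyl]oxolan-2-one
Conditions: Rh2(4R-MPPIM)4 (1 mol %), CH2Cl2, reflux, slow addition of 18 by syringe pump
Reagents that add atoms: none
Why: The divalent rhodium carboxamidate extrudes N2 from the diazoacetate to give an electrophilic rhodium carbene, whose carbon inserts into a C–H bond of the central CH2 of the ArCH2–CH2–CH2–O chain through a three-centre, hydride-transfer-like transition state, forming the lactone C3–C4 bond and releasing the catalyst. The closest known reaction type is the enantioselective intramolecular C–H insertion of 3-arylpropyl diazoacetates with chiral dirhodium carboxamidates, which gives 4-benzyl γ-butyrolactones. The γ-lactone ring closes by 1,5-insertion, the carbene carbon and the attacked carbon being joined through C(=O)–O–CH2 in a five-membered cyclic transition state. The new centre (lactone C4, R) is set by the catalyst, whose chiral imidazolidinone ester ligands should let only one of the two diastereotopic hydrogens of the CH2 reach the carbene; the benzofuran stereocentres lie five or more bonds away and should not interfere, and the minor C4 epimer would be a separable diastereomer. The step needs regioselectivity for the central CH2 over O–CH2 (four-ring, deactivated inductively by the ester O) and over the benzylic CH2 (six-ring), and chemoselectivity over the three electron-rich arenes and the benzylic ether C–H bonds. These are secured by the five-ring preference and low electrophilicity of carboxamidate-bound carbenes, by the masking of both hydroxyl groups as benzyl ethers, and by slow addition that keeps the diazo ester dilute.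

Step 12
Reactants: 20 4-(benzyloxy)-3-methoxybenzyl alcohol
Product: 21 4-(benzyloxy)-3-methoxybenzyl bromide
Conditions: PBr3, Et2O, 0 °C
Reagents that add atoms: phosphorus tribromide, BrP(Br)Br
Why: Conversion of an electron-rich benzylic alcohol to its bromide with PBr3 (bromide displacement of the activated phosphite ester) is routine.

Step 13
Reactants: 19 (4R)-4-[(DHB-5-yl)methyl]oxolan-2-one; 21 4-(benzyloxy)-3-methoxybenzyl bromide
Product: 23 (3R,4R)-3-[4-(benzyloxy)-3-methoxybenzyl]-4-[(DHB-5-yl)methyl]oxolan-2-one, via lithium enolate 22 (not isolated)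
Conditions: LiN(SiMe3)2, THF, −78 °C; then 21, DMPU, −78 to −40 °C
Reagents that add atoms: none
Why: Enolate alkylation of a 4-substituted γ-butyrolactone, in which the benzylic bromide approaches the planar enolate anti to the C4 substituent, should give the 3,4-trans lactone (C3 R), as is usual for dibenzylbutyrolactones.

Step 14
Reactants: 23 (3R,4R)-3-[4-(benzyloxy)-3-methoxybenzyl]-4-[(DHB-5-yl)methyl]oxolan-2-one
Product: 24 lappaol A, (3R,4R)-3-(4-hydroxy-3-methoxybenzyl)-4-{[(2S,3R)-2-(4-hydroxy-3-methoxyphenyl)-3-(hydroxymethyl)-7-methoxy-2,3-dihydro-1-benzofuran-5-yl]methyl}oxolan-2-one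
Conditions: H2 (1 atm), Pd/C, EtOAc/MeOH, rt
Reagents that add atoms: none
Why: Catalytic hydrogenolysis should cleave the three O-benzyl bonds under neutral conditions that leave the lactone, the methyl ethers and the cyclic benzylic ether intact if the reaction is stopped at complete debenzylation; no stereocentre is touched.

**Compound list**

1 | 5-allyl-2-hydroxy-3-methoxybenzaldehyde | O=Cc1cc(CC=C)cc(OC)c1O | starting material
2 | 5-allyl-3-methoxy-2-(methoxymethoxy)benzaldehyde | O=Cc1cc(CC=C)cc(OC)c1OCOC | intermediate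
3 | 1-[5-allyl-3-methoxy-2-(methoxymethoxy)phenyl]-2,2,2-trichloroethan-1-ol (racemic) | OC(c1cc(CC=C)cc(OC)c1OCOC)C(Cl)(Cl)Cl | intermediate
4 | [5-allyl-3-methoxy-2-(methoxymethoxy)phenyl]acetic acid | OC(=O)Cc1cc(CC=C)cc(OC)c1OCOC | intermediate
5 | (S)-4-benzyl-1,3-oxazolidin-2-one | O=C1N[C@@H](Cc2ccccc2)CO1 | starting material
6 | mixed anhydride of 4 with pivalic acid | CC(C)(C)C(=O)OC(=O)Cc1cc(CC=C)cc(OC)c1OCOC | intermediate
7 | (4S)-3-{[5-allyl-3-methoxy-2-(methoxymethoxy)phenyl]acetyl}-4-benzyl-1,3-oxazolidin-2-one | O=C(Cc1cc(CC=C)cc(OC)c1OCOC)N1[C@@H](Cc2ccccc2)COC1=O | intermediate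
8 | 4-(benzyloxy)-3-methoxybenzaldehyde | O=Cc1ccc(OCc2ccccc2)c(OC)c1 | starting material
9 | dibutylboron Z-enolate of 7 | CCCCB(CCCC)O/C(=C\c1cc(CC=C)cc(OC)c1OCOC)N1[C@@H](Cc2ccccc2)COC1=O | intermediate
10 | (4S)-3-[(2S,3S)-2-[5-allyl-3-methoxy-2-(methoxymethoxy)phenyl]-3-[4-(benzyloxy)-3-methoxyphenyl]-3-hydroxypropanoyl]-4-benzyl-1,3-oxazolidin-2-one | O=C(N1[C@@H](Cc2ccccc2)COC1=O)[C@@H](c1cc(CC=C)cc(OC)c1OCOC)[C@H](O)c1ccc(OCc2ccccc2)c(OC)c1 | intermediate
11 | (1S,2R)-2-[5-allyl-3-methoxy-2-(methoxymethoxy)phenyl]-1-[4-(benzyloxy)-3-methoxyphenyl]propane-1,3-diol | C=CCc1cc(OC)c(OCOC)c(c1)[C@H](CO)[C@H](O)c1ccc(OCc2ccccc2)c(OC)c1 | intermediate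
12 | (1S,2R)-2-(5-allyl-2-hydroxy-3-methoxyphenyl)-1-[4-(benzyloxy)-3-methoxyphenyl]propane-1,3-diol | C=CCc1cc(OC)c(O)c(c1)[C@H](CO)[C@H](O)c1ccc(OCc2ccccc2)c(OC)c1 | intermediate
13 | [(2S,3R)-5-allyl-2-[4-(benzyloxy)-3-methoxyphenyl]-7-methoxy-2,3-dihydro-1-benzofuran-3-yl]methanol | C=CCc1cc(OC)c2c(c1)[C@H](CO)[C@@H](c1ccc(OCc3ccccc3)c(OC)c1)O2 | intermediate
14 | (2S,3R)-5-allyl-2-[4-(benzyloxy)-3-methoxyphenyl]-3-[(benzyloxy)methyl]-7-methoxy-2,3-dihydro-1-benzofuran | C=CCc1cc(OC)c2c(c1)[C@H](COCc1ccccc1)[C@@H](c1ccc(OCc3ccccc3)c(OC)c1)O2 | intermediate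
15 | B-[3-(DHB-5-yl)propyl]-9-borabicyclo[3.3.1]nonane | C(CCc1cc(OC)c2c(c1)[C@H](COCc1ccccc1)[C@@H](c1ccc(OCc3ccccc3)c(OC)c1)O2)B1C2CCCC1CCC2 | intermediate
16 | 3-(DHB-5-yl)propan-1-ol | OCCCc1cc(OC)c2c(c1)[C@H](COCc1ccccc1)[C@@H](c1ccc(OCc3ccccc3)c(OC)c1)O2 | intermediate
17 | 3-(DHB-5-yl)propyl glyoxylate p-toluenesulfonylhydrazone | Cc1ccc(cc1)S(=O)(=O)NN=CC(=O)OCCCc1cc(OC)c2c(c1)[C@H](COCc1ccccc1)[C@@H](c1ccc(OCc3ccccc3)c(OC)c1)O2 | intermediate
18 | 3-(DHB-5-yl)propyl diazoacetate | [N-]=[N+]=CC(=O)OCCCc1cc(OC)c2c(c1)[C@H](COCc1ccccc1)[C@@H](c1ccc(OCc3ccccc3)c(OC)c1)O2 | intermediate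
19 | (4R)-4-[(DHB-5-yl)methyl]oxolan-2-one | O=C1C[C@@H](Cc2cc(OC)c3c(c2)[C@H](COCc2ccccc2)[C@@H](c2ccc(OCc4ccccc4)c(OC)c2)O3)CO1 | intermediate
20 | 4-(benzyloxy)-3-methoxybenzyl alcohol | OCc1ccc(OCc2ccccc2)c(OC)c1 | starting material
21 | 4-(benzyloxy)-3-methoxybenzyl bromide | BrCc1ccc(OCc2ccccc2)c(OC)c1 | intermediate
22 | lithium enolate of 19 | [Li]OC1=C[C@@H](Cc2cc(OC)c3c(c2)[C@H](COCc2ccccc2)[C@@H](c2ccc(OCc4ccccc4)c(OC)c2)O3)CO1 | intermediate
23 | (3R,4R)-3-[4-(benzyloxy)-3-methoxybenzyl]-4-[(DHB-5-yl)methyl]oxolan-2-one (tri-O-benzyl lappaol A) | COc1cc(C[C@H]2C(=O)OC[C@@H]2Cc2cc(OC)c3c(c2)[C@H](COCc2ccccc2)[C@@H](c2ccc(OCc4ccccc4)c(OC)c2)O3)ccc1OCc1ccccc1 | intermediate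
24 | lappaol A | COc1cc(C[C@H]2C(=O)OC[C@@H]2Cc2cc(OC)c3c(c2)[C@H](CO)[C@@H](c2ccc(O)c(OC)c2)O3)ccc1O | target

**Count**

Total steps: 14. Longest linear sequence: 13 (steps 1 to 11, 13, 14); step 12 is a one-step side branch.

**Steps most likely to fail**

Step 11. The carbene may insert at the benzylic CH2 of the chain, attack an electron-rich arene or a benzylic ether C–H bond, or dimerise, and catalyst control over which hydrogen is taken may be incomplete on this large substrate. The fallback closes the lactone through its C–O bond under auxiliary control and sets out from 16. Oxidation (TEMPO cat., PhI(OAc)2, MeCN/H2O) should give 3-(DHB-5-yl)propanoic acid F1, which is coupled with 5 (PivCl, Et3N, LiCl, THF) to the N-acyloxazolidinone F2. Evans alkylation (NaN(SiMe3)2, THF, −78 °C; tert-butyl bromoacetate) anti to the auxiliary benzyl group should give the (3R) succinate imide F3. LiBH4 (THF, 0 °C) reduces the imide carbonyl selectively to the tert-butyl (3R)-hydroxy ester F4, and acid (TsOH cat., toluene, 80 °C) lactonises F4, returning to the route at 19.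

Step 3. With an electron-rich aryl group the benzylic carbon may ionise and be captured by hydroxide or alkoxide instead of hydride, and the acetal may be lost during acidification. The fallback is a cyanide-based homologation that sets out from 2 and bypasses step 2 as well. Van Leusen reductive cyanation (TosMIC, KOtBu, DME, −40 °C; then MeOH, reflux) should give the arylacetonitrile F5, and basic hydrolysis (KOH, EtOH/H2O, reflux; careful acidification to pH 4) returns to the route at 4.

Step 7. The benzylic cation may lose formaldehyde from the neighbouring CH2OH carbon (retro-Prins fragmentation) or eliminate instead of closing the ring, and trans selectivity may be incomplete. The fallback closes the ring before the auxiliary is removed, when no hydroxymethyl group is present, and sets out from 10. Acid (HCl, MeOH/THF, 40 °C) should remove the acetal and close the ring to the trans-dihydrobenzofuran-3-carbonyl oxazolidinone F6, and LiBH4 (MeOH, THF, 0 °C) then cleaves the auxiliary reductively, returning to the route at 13.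

**Further compounds**

F1 | step 11 | 3-(DHB-5-yl)propanoic acid | OC(=O)CCc1cc(OC)c2c(c1)[C@H](COCc1ccccc1)[C@@H](c1ccc(OCc3ccccc3)c(OC)c1)O2
F2 | step 11 | (4S)-4-benzyl-3-[3-(DHB-5-yl)propanoyl]-1,3-oxazolidin-2-one | O=C(CCc1cc(OC)c2c(c1)[C@H](COCc1ccccc1)[C@@H](c1ccc(OCc3ccccc3)c(OC)c1)O2)N1[C@@H](Cc2ccccc2)COC1=O
F3 | step 11 | tert-butyl (3R)-4-[(4S)-4-benzyl-2-oxo-1,3-oxazolidin-3-yl]-3-[(DHB-5-yl)methyl]-4-oxobutanoate | CC(C)(C)OC(=O)C[C@@H](Cc1cc(OC)c2c(c1)[C@H](COCc1ccccc1)[C@@H](c1ccc(OCc3ccccc3)c(OC)c1)O2)C(=O)N1[C@@H](Cc2ccccc2)COC1=O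
F4 | step 11 | tert-butyl (3R)-3-[(DHB-5-yl)methyl]-4-hydroxybutanoate | CC(C)(C)OC(=O)C[C@@H](Cc1cc(OC)c2c(c1)[C@H](COCc1ccccc1)[C@@H](c1ccc(OCc3ccccc3)c(OC)c1)O2)CO
F5 | step 3 | [5-allyl-3-methoxy-2-(methoxymethoxy)phenyl]acetonitrile | N#CCc1cc(CC=C)cc(OC)c1OCOC
F6 | step 7 | (4S)-3-{[(2S,3S)-5-allyl-2-[4-(benzyloxy)-3-methoxyphenyl]-7-methoxy-2,3-dihydro-1-benzofuran-3-yl]carbonyl}-4-benzyl-1,3-oxazolidin-2-one | C=CCc1cc(OC)c2c(c1)[C@H](C(=O)N1[C@@H](Cc3ccccc3)COC1=O)[C@@H](c1ccc(OCc3ccccc3)c(OC)c1)O2
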